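**Retrosynthetic overview**
- The target comes from its 2,12-diol by a final double butyrylation. The diol comes from an open-chain α-hydroxy aldehyde in one chromium-mediated operation: intramolecular γ-chloroallylation makes C6–C7 (ten-membered ring, Cl, exocyclic methylene, C6, C7), and the new 7-hydroxyl closes the γ-lactone on C19.
- The aldehyde comes from a ring A ketone carrying a Seebach dioxolanone (C7, C8, C17–C19 from (S)-malic acid; C17 by Fráter–Seebach methylation, C8 by enolate acylation). C9 is set by hydroxyl-directed reduction and C2 by asymmetric addition of a chloro-enyne made from 1,3-dichloroacetone.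
- Ring A comes from a Diels–Alder reaction of an ene-dione with a silyloxydiene, elimination to a cyclohexadiene, face-selective dihydroxylation (C11, C12) and directed epoxidation (C13, C14).
- Ring order: dioxolanone (temporary) → ring A → epoxide → ten-membered ring and γ-lactone together.

Assumption: the catalyst and ligand enantiomers named in steps 8 and 12 are taken to give the drawn sense of induction; if either proved opposite, its mirror image would be used.

Locants C1–C20 are those of the briarane skeleton of the target (ring A = C1, C10–C14; C15 and C20 are the methyls on C1 and C11; C16 is the exocyclic methylene carbon; C17–C19 are lactone carbons with methyl C18). α is the ring A face carrying H-10; β is the face carrying the C1 methyl.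

**Route**

Step 1
Reactants: 1 dimethyl (S)-malate
Product: 3 dimethyl (2S,3R)-2-hydroxy-3-methylbutanedioate, via dilithium alkoxide enolate 2 (not isolated)
Conditions: LiN(i-Pr)2 (2.2 equiv), THF, −78 → −20 °C; MeI, −78 → 0 °C
Reagents that add atoms: iodomethane, CI
Why: Fráter–Seebach alkylation, in which the chelated dilithium alkoxide enolate is methylated anti to the alkoxide oxygen (about 10:1) and so sets the future C17 as 3R.

Step 2
Reactants: 3 dimethyl (2S,3R)-2-hydroxy-3-methylbutanedioate
Product: 4 (2S,3R)-2-hydroxy-3-methylbutanedioic acid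
Conditions: KOH (2.5 equiv), MeOH/H2O, 0 → 23 °C; HCl work-up
Reagents that add atoms: potassium hydroxide, [K+].[OH-]
Why: Ester saponification, which leaves both centres intact because the carboxylate-flanked α-carbons are not enolised by cold hydroxide.

Step 3
Reactants: 4 (2S,3R)-2-hydroxy-3-methylbutanedioic acid, 5 pivalaldehyde
Product: 6 (2R)-2-[(2S,4S)-2-tert-butyl-5-oxo-1,3-dioxolan-4-yl]propanoic acid
Conditions: TsOH·H2O (cat.), H2SO4 (cat.), pentane, reflux, Dean–Stark trap
Reagents that add atoms: none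
Why: Seebach acetalisation of the α-hydroxy acid (self-regeneration of stereocentres), which gives under thermodynamic control the cis-2-tert-butyl-1,3-dioxolan-4-one whose new acetal centre (S) later relays the configuration of C8.

Step 4
Reactants: 6 (2R)-2-[(2S,4S)-2-tert-butyl-5-oxo-1,3-dioxolan-4-yl]propanoic acid
Product: 7 tert-butyl (2R)-2-[(2S,4S)-2-tert-butyl-5-oxo-1,3-dioxolan-4-yl]propanoate
Conditions: t-BuOC(=NH)CCl3 (1.5 equiv), CH2Cl2/cyclohexane, 23 °C
Reagents that add atoms: tert-butyl 2,2,2-trichloroacetimidate, CC(C)(C)OC(=N)C(Cl)(Cl)Cl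
Why: Trichloroacetimidate esterification, which needs neither base nor strong acid so the acetal and both centres survive, and which gives an ester too hindered to be attacked later by the 9-hydroxyl or by i-Bu2AlH.

Step 5
Reactants: 7 tert-butyl (2R)-2-[(2S,4S)-2-tert-butyl-5-oxo-1,3-dioxolan-4-yl]propanoate, 8 3-methylbut-2-enoyl chloride
Product: 10 tert-butyl (2R)-2-[(2S,4R)-2-tert-butyl-4-(3-methylbut-2-enoyl)-5-oxo-1,3-dioxolan-4-yl]propanoate, via lithium enolate 9 (not isolated)
Conditions: LiN(SiMe3)2 (1.05 equiv), THF, −78 °C; then cannulated into 8 (1.3 equiv), THF, −78 °C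
Reagents that add atoms: none
Why: Claisen-type C-acylation of the Seebach dioxolanone enolate, which is attacked on the face opposite the tert-butyl group so that the acyl group replaces the hydrogen with retention and C8 becomes quaternary with the configuration of the target.

Step 6
Reactants: 10 tert-butyl (2R)-2-[(2S,4R)-2-tert-butyl-4-(3-methylbut-2-enoyl)-5-oxo-1,3-dioxolan-4-yl]propanoate
Product: 11 tert-butyl (2R)-2-[(2S,4R)-2-tert-butyl-4-[(2E)-3-methyl-4-oxobut-2-enoyl]-5-oxo-1,3-dioxolan-4-yl]propanoate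
Conditions: SeO2 (1.5 equiv), 1,4-dioxane, 85 °C
Reagents that add atoms: selenium dioxide, O=[Se]=O
Why: Riley allylic oxidation (ene reaction then [2,3]-sigmatropic shift), which is selective for the methyl group trans to the acyl group of a β,β-dimethyl enone and so gives the (E)-ene-dione in which the future C2 and C9 are trans.

Step 7
Reactants: 12 (E)-pent-2-enal
Product: 13 (1E,3E)-1-(triethylsilyloxy)penta-1,3-diene
Conditions: Et3SiOTf (1.1 equiv), Et3N (1.5 equiv), Et2O, 0 → 23 °C
Reagents that add atoms: triethylsilyl trifluoromethanesulfonate, CC[Si](CC)(CC)OS(=O)(=O)C(F)(F)F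
Why: Silyl dienol ether formation (O-silylation of the enal then γ-deprotonation), the usual route to (1E,3E)-1-silyloxy-1,3-dienes.

Step 8
Reactants: 11 ene-dione dienophile, 13 (1E,3E)-1-(triethylsilyloxy)penta-1,3-diene
Product: 15 Diels–Alder adduct 14-ol (ring A cyclohex-12-ene: 1α-CHO; 1β-CH3; 14α-OH; 11α-CH3; 10β-acyl dioxolanone), via silyl ether adduct 14 (not isolated)
Conditions: (R)-3,3-diphenyl-1-(o-tolyl)tetrahydropyrrolo[1,2-c][1,3,2]oxazaborole·Tf2NH (20 mol %), CH2Cl2, −78 °C; then 1 M HCl, THF, 0 °C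
Reagents that add atoms: none
Why: Catalytic enantioselective Diels–Alder reaction (chiral oxazaborolidinium activation of the formyl group), in which the strongly donating silyloxy group makes the methyl-bearing diene terminus bond to C10 (β to the activated aldehyde), the E dienophile fixes C2 and C9 trans, and the catalyst shields one enal face to set C1 and C10, the endo-derived centres at C11 and C14 being removed in step 9.

Step 9
Reactants: 15 Diels–Alder adduct 14-ol
Product: 17 ring A cyclohexa-11,13-diene aldehyde (1α-CHO; 1β-CH3; 10β-acyl dioxolanone), via allylic acetate 16 (not isolated)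
Conditions: Ac2O (1.5 equiv), Et3N (3 equiv), DMAP (0.1 equiv), THF, 0 → 23 °C; then Pd(PPh3)4 (5 mol %), 65 °C
Reagents that add atoms: none
Why: Acetylation then Tsuji-type palladium-catalysed 1,4-elimination, in which zerovalent palladium ionises the allylic acetate and the π-allyl complex can only lose H-11 (C1 is quaternary), giving the C11=C12/C13=C14 diene with C1 and C10 untouched.

Step 10
Reactants: 18 1,3-dichloropropan-2-one
Product: 19 1-chloro-2-(chloromethyl)but-3-yn-2-ol
Conditions: HC≡CMgBr (1.1 equiv), THF, −78 °C; NH4Cl (aq) at −78 °C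
Reagents that add atoms: ethynylmagnesium bromide, C#C[Mg]Br
Why: Grignard addition to the ketone, quenched cold so that the chlorohydrin alkoxide does not close to an epoxide.

Step 11
Reactants: 19 1-chloro-2-(chloromethyl)but-3-yn-2-ol
Product: 20 1-chloro-2-(chloromethyl)but-1-en-3-yne (E/Z mixture)
Conditions: methyl N-(triethylammoniosulfonyl)carbamate (Burgess reagent, 1.3 equiv), benzene, 50 °C
Reagents that add atoms: none
Why: Burgess dehydration (syn elimination, Ei) of the tertiary propargylic alcohol toward a chloromethyl group, giving the chloro-enyne as an E/Z mixture that converges in step 20 because the derived allylchromium species equilibrates.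

Step 12
Reactants: 17 ring A cyclohexadiene aldehyde, 20 1-chloro-2-(chloromethyl)but-1-en-3-yne
Product: 22 C2 propargylic alcohol (2-OH configured as in the target; chloro-enyne side chain), via alkynyl(methyl)zinc 21 (not isolated)
Conditions: Me2Zn (3 equiv), (S,S)-2,6-bis[[2-(hydroxydiphenylmethyl)pyrrolidin-1-yl]methyl]-4-methylphenol (ProPhenol, 20 mol %), Ph3PO (40 mol %), 20 (3 equiv), toluene, 0 °C; then 17, 0 °C
Reagents that add atoms: none
Why: Trost ProPhenol zinc-catalysed asymmetric alkynylation, in which the dinuclear zinc catalyst delivers the alkynylzinc to one face of the hindered aldehyde and sets C2 under reagent control, while the ketone, the esters and the allylic chloride are inert to the organozinc species.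

Step 13
Reactants: 22 C2 propargylic alcohol
Product: 23 11α,12α-diol
Conditions: OsO4 (2 mol %), N-methylmorpholine N-oxide (1.1 equiv), acetone/H2O, 0 °C
Reagents that add atoms: osmium tetroxide, O=[Os](=O)(=O)=O; N-methylmorpholine N-oxide, C[N+]1([O-])CCOCC1
Why: Upjohn syn-dihydroxylation, which takes the most electron-rich (trisubstituted) C11=C12 bond from the α face, anti to the bulky C10 acyl group, and so sets C11 and C12 while the electron-poor chloroalkene and the alkyne are spared.

Step 14
Reactants: 23 11α,12α-diol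
Product: 24 13α,14α-epoxide
Conditions: VO(acac)2 (5 mol %), t-BuOOH (1.5 equiv), CH2Cl2, 0 → 23 °C
Reagents that add atoms: tert-butyl hydroperoxide, CC(C)(C)OO
Why: Hydroxyl-directed vanadium-catalysed epoxidation (Sharpless–Michaelson), in which the vanadate ester of the allylic 12-OH delivers oxygen to the same α face of C13=C14 and sets C13 and C14.

Step 15
Reactants: 24 13α,14α-epoxide
Product: 25 2,12-bis(triethylsilyl) ether
Conditions: Et3SiCl (3 equiv), imidazole (6 equiv), DMAP (0.1 equiv), DMF, 23 °C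
Reagents that add atoms: chlorotriethylsilane, CC[Si](Cl)(CC)CC
Why: Silyl ether formation at the two secondary hydroxyls (C2, C12) only, the tertiary 11-OH being too hindered and staying free as the directing group for step 17.

Step 16
Reactants: 25 2,12-bis(triethylsilyl) ether
Product: 26 (3Z)-diene ketone
Conditions: H2 (1 atm), Pd/CaCO3 poisoned with Pb(OAc)2, quinoline, EtOAc, 0 °C
Reagents that add atoms: none
Why: Lindlar semi-hydrogenation, whose syn addition of hydrogen gives the (3Z)-alkene and whose poisoned palladium surface does not hydrogenolyse the allylic chloride or reduce the chloroalkene.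

Step 17
Reactants: 26 (3Z)-diene ketone
Product: 27 9-alcohol
Conditions: Me4NBH(OAc)3 (8 equiv), MeCN/AcOH (1:1), −30 → −20 °C
Reagents that add atoms: none
Why: Evans–Saksena directed reduction, in which the 11-hydroxyl binds boron and delivers hydride intramolecularly through a chair transition state fused trans to ring A, giving the 1,3-anti diol and hence the required C9 configuration.

Step 18
Reactants: 27 9-alcohol
Product: 28 9-acetate
Conditions: Ac2O (5 equiv), pyridine, DMAP (0.2 equiv), CH2Cl2, 23 °C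
Reagents that add atoms: acetic anhydride, CC(=O)OC(C)=O
Why: DMAP-catalysed acetylation of the only free secondary hydroxyl (C9), the tertiary 11-OH not reacting.

Step 19
Reactants: 28 9-acetate
Product: 30 α-hydroxy aldehyde (C7 aldehyde; free 8-OH), via dioxolanol lactol 29 (not isolated)
Conditions: i-Bu2AlH (2.2 equiv), CH2Cl2, −78 °C; potassium sodium tartrate (aq); SiO2
Reagents that add atoms: none
Why: Partial reduction of a lactone to a lactol, selective because the acylal-type carbonyl of the dioxolanone is the most electrophilic and least shielded acyl group (the neopentyl acetate and the tert-butyl ester react more slowly at −78 °C), after which the lactol sheds pivalaldehyde to give the α-hydroxy aldehyde, whose C8 cannot epimerise.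

Step 20
Reactants: 30 α-hydroxy aldehyde
Product: 33 2,12-diol macrolactone (target lacking both butyryl groups), via allylchromium dichloride 31 (not isolated), via macrocyclic chlorohydrin 32 (not isolated)
Conditions: CrCl2 (8 equiv), LiI (0.2 equiv), THF, 23 °C, 30 added over 10 h (final 2 mM); then CF3CO2H/H2O (9:1), 0 °C, same flask
Reagents that add atoms: none
Why: Proposed new method: divalent chromium reduces the allylic C–Cl bond to a γ-chloroallylchromium species (trivalent chromium) that adds through its chlorine-bearing γ-carbon to the aldehyde in a chair (Zimmerman–Traxler) transition state, which closes the ten-membered ring, places C6–Cl anti to C7–O and, by Felkin–Anh approach anti to the C8–O bond past the smaller C17 branch, sets C7, before the acid strips the silyl ethers and lets the new 7-hydroxyl close the γ-lactone on the tert-butyl ester; the closest known reactions are the Takai-type anti-selective γ-chloroallylation of aldehydes with CrCl2 and the chromium-mediated intramolecular allylation–lactonisation used to close ten-membered germacranolide rings.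

Step 21
Reactants: 33 2,12-diol macrolactone
Product: 34 CNP0188106.1 (target)
Conditions: (n-PrCO)2O (4 equiv), pyridine, DMAP (0.2 equiv), CH2Cl2, 0 → 23 °C
Reagents that add atoms: butanoic anhydride, CCCC(=O)OC(=O)CCC
Why: DMAP-catalysed acylation of the two secondary hydroxyls (C2, C12), the tertiary hydroxyls at C8 and C11 being unreactive under these conditions.

**Compound list**

1 | dimethyl (S)-malate | COC(=O)C[C@H](O)C(=O)OC | starting material
2 | dilithium alkoxide enolate of 1 | [Li+].[Li+].COC([O-])=C[C@H]([O-])C(=O)OC | intermediate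
3 | dimethyl (2S,3R)-2-hydroxy-3-methylbutanedioate | COC(=O)[C@H](C)[C@H](O)C(=O)OC | intermediate
4 | (2S,3R)-2-hydroxy-3-methylbutanedioic acid | OC(=O)[C@H](C)[C@H](O)C(=O)O | intermediate
5 | pivalaldehyde (2,2-dimethylpropanal) | CC(C)(C)C=O | starting material
6 | (2R)-2-[(2S,4S)-2-tert-butyl-5-oxo-1,3-dioxolan-4-yl]propanoic acid | CC(C)(C)[C@H]1O[C@@H]([C@@H](C)C(O)=O)C(=O)O1 | intermediate
7 | tert-butyl (2R)-2-[(2S,4S)-2-tert-butyl-5-oxo-1,3-dioxolan-4-yl]propanoate | CC(C)(C)[C@H]1O[C@@H]([C@@H](C)C(=O)OC(C)(C)C)C(=O)O1 | intermediate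
8 | 3-methylbut-2-enoyl chloride | CC(C)=CC(Cl)=O | starting material
9 | lithium enolate of 7 (lithium 1,3-dioxol-4-olate) | [Li+].CC(C)(C)[C@H]1OC([C@@H](C)C(=O)OC(C)(C)C)=C([O-])O1 | intermediate
10 | tert-butyl (2R)-2-[(2S,4R)-2-tert-butyl-4-(3-methylbut-2-enoyl)-5-oxo-1,3-dioxolan-4-yl]propanoate | CC(C)=CC(=O)[C@]1(O[C@H](C(C)(C)C)OC1=O)[C@@H](C)C(=O)OC(C)(C)C | intermediate
11 | tert-butyl (2R)-2-[(2S,4R)-2-tert-butyl-4-[(2E)-3-methyl-4-oxobut-2-enoyl]-5-oxo-1,3-dioxolan-4-yl]propanoate (ene-dione dienophile) | O=C/C(C)=C/C(=O)[C@]1(O[C@H](C(C)(C)C)OC1=O)[C@@H](C)C(=O)OC(C)(C)C | intermediate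
12 | (E)-pent-2-enal | CC/C=C/C=O | starting material
13 | (1E,3E)-1-(triethylsilyloxy)penta-1,3-diene | C/C=C/C=C/O[Si](CC)(CC)CC | intermediate
14 | Diels–Alder adduct, 14α-triethylsilyl ether (endo isomer drawn: 1α-CHO, 1β-CH3, 11α-CH3, 10β-acyl dioxolanone, C12=C13) | O=C[C@@]1(C)[C@@H](O[Si](CC)(CC)CC)C=C[C@@H](C)[C@@H]1C(=O)[C@]2(O[C@H](C(C)(C)C)OC2=O)[C@@H](C)C(=O)OC(C)(C)C | intermediate
15 | Diels–Alder adduct, 14α-alcohol | O=C[C@@]1(C)[C@@H](O)C=C[C@@H](C)[C@@H]1C(=O)[C@]2(O[C@H](C(C)(C)C)OC2=O)[C@@H](C)C(=O)OC(C)(C)C | intermediate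
16 | Diels–Alder adduct, 14α-acetate | O=C[C@@]1(C)[C@@H](OC(C)=O)C=C[C@@H](C)[C@@H]1C(=O)[C@]2(O[C@H](C(C)(C)C)OC2=O)[C@@H](C)C(=O)OC(C)(C)C | intermediate
17 | ring A cyclohexa-11,13-diene: 1α-formyl, 1β-methyl, 11-methyl, 10β-acyl dioxolanone, H-10 α | O=C[C@@]1(C)C=CC=C(C)[C@@H]1C(=O)[C@]2(O[C@H](C(C)(C)C)OC2=O)[C@@H](C)C(=O)OC(C)(C)C | intermediate
18 | 1,3-dichloropropan-2-one | ClCC(=O)CCl | starting material
19 | 1-chloro-2-(chloromethyl)but-3-yn-2-ol | OC(CCl)(CCl)C#C | intermediate
20 | 1-chloro-2-(chloromethyl)but-1-en-3-yne (E/Z mixture, alkene geometry left open) | ClCC(=CCl)C#C | intermediate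
21 | methyl[4-chloro-3-(chloromethyl)but-3-en-1-ynyl]zinc | C[Zn]C#CC(=CCl)CCl | intermediate
22 | C2 propargylic alcohol of 17 (C2 as in the target; C3≡C4; C5(=CHCl)CH2Cl side chain, chloroalkene E/Z mixture) | ClCC(=CCl)C#C[C@H](O)[C@@]1(C)C=CC=C(C)[C@@H]1C(=O)[C@]2(O[C@H](C(C)(C)C)OC2=O)[C@@H](C)C(=O)OC(C)(C)C | intermediate
23 | 11α,12α-diol (C13=C14 retained) | ClCC(=CCl)C#C[C@H](O)[C@@]1(C)C=C[C@@H](O)[C@@](C)(O)[C@@H]1C(=O)[C@]2(O[C@H](C(C)(C)C)OC2=O)[C@@H](C)C(=O)OC(C)(C)C | intermediate
24 | 13α,14α-epoxy-11α,12α-diol | ClCC(=CCl)C#C[C@H](O)[C@@]1(C)[C@H]3O[C@H]3[C@@H](O)[C@@](C)(O)[C@@H]1C(=O)[C@]2(O[C@H](C(C)(C)C)OC2=O)[C@@H](C)C(=O)OC(C)(C)C | intermediate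
25 | 2,12-bis(triethylsilyl) ether of 24 (11-OH free) | ClCC(=CCl)C#C[C@H](O[Si](CC)(CC)CC)[C@@]1(C)[C@H]3O[C@H]3[C@@H](O[Si](CC)(CC)CC)[C@@](C)(O)[C@@H]1C(=O)[C@]2(O[C@H](C(C)(C)C)OC2=O)[C@@H](C)C(=O)OC(C)(C)C | intermediate
26 | (3Z)-alkene from 25 (C9 ketone) | ClCC(=CCl)/C=C\[C@H](O[Si](CC)(CC)CC)[C@@]1(C)[C@H]3O[C@H]3[C@@H](O[Si](CC)(CC)CC)[C@@](C)(O)[C@@H]1C(=O)[C@]2(O[C@H](C(C)(C)C)OC2=O)[C@@H](C)C(=O)OC(C)(C)C | intermediate
27 | 9-alcohol (C9 as in the target, anti to 11-OH) | ClCC(=CCl)/C=C\[C@H](O[Si](CC)(CC)CC)[C@@]1(C)[C@H]3O[C@H]3[C@@H](O[Si](CC)(CC)CC)[C@@](C)(O)[C@@H]1[C@H](O)[C@]2(O[C@H](C(C)(C)C)OC2=O)[C@@H](C)C(=O)OC(C)(C)C | intermediate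
28 | 9-acetate | ClCC(=CCl)/C=C\[C@H](O[Si](CC)(CC)CC)[C@@]1(C)[C@H]3O[C@H]3[C@@H](O[Si](CC)(CC)CC)[C@@](C)(O)[C@@H]1[C@H](OC(C)=O)[C@]2(O[C@H](C(C)(C)C)OC2=O)[C@@H](C)C(=O)OC(C)(C)C | intermediate
29 | 2-tert-butyl-1,3-dioxolan-4-ol (lactol at C7, anomer mixture) | ClCC(=CCl)/C=C\[C@H](O[Si](CC)(CC)CC)[C@@]1(C)[C@H]3O[C@H]3[C@@H](O[Si](CC)(CC)CC)[C@@](C)(O)[C@@H]1[C@H](OC(C)=O)[C@]2(O[C@H](C(C)(C)C)OC2O)[C@@H](C)C(=O)OC(C)(C)C | intermediate
30 | α-hydroxy aldehyde: C7 aldehyde, free tertiary 8-OH, 9-OAc, C19 tert-butyl ester, allylic chloride side chain | ClCC(=CCl)/C=C\[C@H](O[Si](CC)(CC)CC)[C@@]1(C)[C@H]3O[C@H]3[C@@H](O[Si](CC)(CC)CC)[C@@](C)(O)[C@@H]1[C@H](OC(C)=O)[C@@](O)(C=O)[C@@H](C)C(=O)OC(C)(C)C | intermediate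
31 | allylchromium dichloride from 30 (chromium on C16) | Cl[Cr](Cl)CC(=CCl)/C=C\[C@H](O[Si](CC)(CC)CC)[C@@]1(C)[C@H]3O[C@H]3[C@@H](O[Si](CC)(CC)CC)[C@@](C)(O)[C@@H]1[C@H](OC(C)=O)[C@@](O)(C=O)[C@@H](C)C(=O)OC(C)(C)C | intermediate
32 | macrocyclic chlorohydrin: ten-membered ring closed, 6-Cl, 7-OH, tert-butyl ester and both silyl ethers still present | C=C1/C=C\[C@H](O[Si](CC)(CC)CC)[C@@]2(C)[C@H]3O[C@H]3[C@@H](O[Si](CC)(CC)CC)[C@@](C)(O)[C@@H]2[C@H](OC(C)=O)[C@](O)([C@@H](C)C(=O)OC(C)(C)C)[C@@H](O)[C@H]1Cl | intermediate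
33 | 2,12-diol macrolactone (target with OH in place of both butanoyloxy groups) | C=C1/C=C\[C@H](O)[C@@]2(C)[C@H]3O[C@H]3[C@@H](O)[C@@](C)(O)[C@@H]2[C@H](OC(C)=O)[C@]2(O)[C@@H](C)C(=O)O[C@H]2[C@H]1Cl | intermediate
34 | CNP0188106.1 | C=C1/C=C\[C@H](OC(=O)CCC)[C@@]2(C)[C@H]3O[C@H]3[C@@H](OC(=O)CCC)[C@@](C)(O)[C@@H]2[C@H](OC(C)=O)[C@]2(O)[C@@H](C)C(=O)O[C@H]2[C@H]1Cl | target

**Step count and risks**

Total step count: 21. Longest linear sequence: 18 steps (steps 1–6, 8, 9, 12–21).

Steps most likely to fail:

1. Step 20. The macrocyclisation may give oligomers or the wrong C6/C7 diastereomer, and the acid stage may open the epoxide. Fallback, which forms the lactone ring first and changes the metal: set out from 30 and treat it with CF3CO2H/H2O in CH2Cl2 at 0 °C before any cyclisation. This removes the tert-butyl and silyl groups, and the aldehyde acid closes to the 7-hydroxy γ-lactone (lactol form of the aldehyde acid) F1. Indium powder (zerovalent indium) with NaI in THF/H2O at high dilution then carries out an aqueous Barbier-type intramolecular γ-chloroallylation on the lactol, which reacts through its open aldehyde carboxylate form. Acidification to pH 3 relactonises the γ-hydroxy acid, and the route is rejoined at 33; the macrocyclic chlorohydrin never meets strong acid. The C6/C7 sense under indium would have to be checked.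

2. Step 19. i-Bu2AlH may also cleave the 9-acetate. Fallback, which reverses the order of reduction and acetylation: set out from 27, which has no acetate. Reduce with i-Bu2AlH (3.5 equiv) in CH2Cl2 at −78 °C to the α-hydroxy aldehyde with free 9-hydroxyl F2 (pivalaldehyde is lost on work-up). Then acetylate the single secondary hydroxyl with Ac2O, pyridine and catalytic DMAP at 0 °C; the aldehyde and the tertiary hydroxyls do not react, and the route is rejoined at 30.

3. Step 17. Boron exchange at the hindered tertiary 11-hydroxyl may be too slow for the directed reduction of the neopentyl ketone. Fallback, which uses a Tishchenko hydride shift in place of a borohydride: set out from 26 and run an Evans–Tishchenko reduction with MeCHO (10 equiv) and SmI2 (0.3 equiv; divalent samarium as precatalyst) in THF at −10 °C. The hemiacetal of the 11-hydroxyl delivers hydride intramolecularly and gives the 1,3-anti 11-O-acetyl-9-hydroxy compound F3. Et3N with catalytic DMAP in CH2Cl2 at 40 °C then moves the acetyl group from the tertiary to the secondary oxygen, and the route is rejoined at 28, so step 18 is not needed.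

Further compounds
F1 | step 20 | 7-hydroxy γ-lactone (lactol form of the C7 aldehyde C19 acid; 2-OH and 12-OH free; allylic chloride side chain) | ClCC(=CCl)/C=C\[C@H](O)[C@@]1(C)[C@H]3O[C@H]3[C@@H](O)[C@@](C)(O)[C@@H]1[C@H](OC(C)=O)[C@]2(O)[C@@H](C)C(=O)OC2O
F2 | step 19 | α-hydroxy aldehyde with free 9-hydroxyl (30 lacking the acetyl group) | ClCC(=CCl)/C=C\[C@H](O[Si](CC)(CC)CC)[C@@]1(C)[C@H]3O[C@H]3[C@@H](O[Si](CC)(CC)CC)[C@@](C)(O)[C@@H]1[C@H](O)[C@@](O)(C=O)[C@@H](C)C(=O)OC(C)(C)C
F3 | step 17 | 11-O-acetyl-9-hydroxy compound (1,3-anti) | ClCC(=CCl)/C=C\[C@H](O[Si](CC)(CC)CC)[C@@]1(C)[C@H]3O[C@H]3[C@@H](O[Si](CC)(CC)CC)[C@@](C)(OC(C)=O)[C@@H]1[C@H](O)[C@]2(O[C@H](C(C)(C)C)OC2=O)[C@@H](C)C(=O)OC(C)(C)C
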